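- Your pitfall in a flask with equal charges is a first-order half-life. In the cedar run the electrophile took 10.0 h to reach 50.1%, and after that a longer stretch of 20.0 h to reach 27.2%.

| flask | electrophile | nucleophile | free base | protic impurity | remark | time |
|---|---|---|---|---|---|---|
| maple | 20 mM | 1 equiv | 1 equiv (in portions, 4) | 6 mM | run made earlier; portions every 8.0 h |  |
| cedar | 20 mM | 1 equiv | 1.5 equiv (in portions, 4) | 6 mM | run made earlier; portions every 8.0 h |  |
| Saturday's | 20 mM | 1.00 equiv | 2.00 equiv (in portions, 4) | 6.00 mM | the portions of free base follow each other after 8.0 h, the first at the start | 30 h |
| Wednesday's | 20 mM | 1.00 equiv | 2.00 equiv (in portions, 4) | 6.00 mM | the portions of free base follow each other after 8.0 h, the first at the start | 40 h |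

- maple (time / h: electrophile / %, target / %): 2.50: 80.5, 19.6; 4.00: 71.7, 26.6; 6.00: 66.6, 35.9; 10.0: 53.6, 45.5; 20.0: 38.1, 62.5; 30.0: 27.8, 71.3
- cedar (time / h: electrophile / %, target / %): 2.00: 82.9, 17.3; 6.00: 65.1, 34.4; 10.0: 50.1, 47.7; 15.0: 41.9, 57.1; 25.0: 29.1, 69.5; 30.0: 27.2, 73.7

(scatter of a reading: 1 percentage point)

- steps under discussion: electrophile + nucleophile <-> acid set free + target; nucleophile + acid set free <-> protonated nucleophile; acid set free + free base <-> salt of the base; protic impurity + free base -> quenched reagent

* which of these there is most of at the end, counted by the electrophile in it, Saturday's (electrophile / target)
* which of these there is most of at the end, counted by the electrophile in it, Wednesday's (electrophile / target)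
* the largest of these amounts at the end, in percent of the electrophile charged, Saturday's
* the largest of these amounts at the end, in percent of the electrophile charged, Wednesday's

- Each target uses one electrophile and one nucleophile, and these four flasks charge them equally, so neither is the limiting reagent. If protonated nucleophile stays small, [electrophile] and [nucleophile] fall together, and the forward rate goes as [electrophile] squared.
- My reckoning, with the way back not counted, then gives a target share of t/(t + clock), where the clock is the time in which a one-to-one flask reaches half conversion. The two late cedar readings give 10.8 h, as a reading with its scatter.
- The two late maple readings give 11.8 h, a longer time than the cedar value, and it carries the same scatter. I carry the cedar value, from the nearer recipe, to Saturday's and Wednesday's flasks.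
- The shortest rung is the gap between portions, 8.0 h, shorter than the clock, so I do not reckon the portions one by one.
- The next rung is the clock. The longest is the run: Saturday's flask lasts 2.79 clocks and Wednesday's 3.72.
- In this reckoning, past one clock, target outweighs electrophile. I reckon target at 73.6% in Saturday's flask and 78.8% in Wednesday's.
- The forecast says target at 74% for Saturday's flask and target at 79% for Wednesday's, holding that “Extra base barely changes the rate”. It stands on the same readings as my reckoning, so the two are not independent.

    electrophile + nucleophile ⇌ acid set free + target (K = 0.210, k = 4.80 M⁻¹ h⁻¹)
    nucleophile + acid set free ⇌ protonated nucleophile, settled at all times (K = 2100 M⁻¹)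
    acid set free + free base ⇌ salt of the base, settled at all times (K = 2.50 × 10⁵ M⁻¹)
    protic impurity + free base → quenched reagent (k = 7.90 M⁻¹ h⁻¹)

- Saturday's flask gives target at 73.9%, and Wednesday's gives target at 79.1%, as forecast. Of the settings tried, each moved alone by the same factor, Wednesday's target shifted in this order: nucleophile (13 points), then electrophile (4.6 points), then free base (0.27 points), then protic impurity (under 0.05 points). The clock also serves inside Wednesday's run: at 20.0 h it gives electrophile 35.1%, and the flask held 34.6%.
- Take the neighbour of Saturday's flask with 0.250 equiv of nucleophile, now the limiting reagent. Its balance caps target at 25.0%, and the same clock with unequal charges leaves electrophile at 77.4% and target at 22.6%.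
- That neighbour computes to 77.2% electrophile and 22.8% target, with 8.9% of its nucleophile left.

(The readings are calculated for an exercise; the scatter is artificial.)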